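The rate constants are invented; the rest is arithmetic.

Amounts first: 0.162 M of reagent meets 0.17 M of substrate over 3.4 mM of free catalyst, and reagent is also lost to itself.

substrate 0.17 M; reagent 0.162 M; free catalyst 3.4 mM

    reagent + free catalyst ⇌ catalyst intermediate A (K1 = 65 M⁻¹, k1 = 5.0 M⁻¹ s⁻¹)
    substrate + catalyst intermediate A → catalyst intermediate B (k2 = 5.3 M⁻¹ s⁻¹)
    catalyst intermediate B → free catalyst + product (k3 = 0.22 s⁻¹)
    2 reagent → homo dimer (k4 = 0.075 M⁻¹ s⁻¹)

* the form that holds most of the catalyst when 30% of the substrate are converted (catalyst intermediate A / free catalyst / catalyst intermediate B)
* its share of the catalyst then
* apparent order in reagent when 30% of the substrate are converted (percent change of the rate of making product for one percent more reagent charged)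

- where a step has two of a species, its rate is k times that concentration squared, and two are used at each turn
- charge of substrate (flask): 0.17 M

Two chemists dispute where the catalyst sits when 30% of the substrate is converted. The first reads the charge: the equilibrium constant of binding times c(reagent) is 11, and catalyst intermediate A moves on at 0.90 s⁻¹ while catalyst intermediate B breaks up more slowly, at 0.22 s⁻¹. So catalyst intermediate B is the resting state, with 65.0% of the catalyst as charged. The second answers that homo dimer formation uses reagent 1.4 times as fast as forward binding at the start, so the charge is the wrong place to look.

My own reckoning joins the two ends. At c(substrate) of 0.119 M, catalyst intermediate A leaves backward at 0.0769 s⁻¹ and onward at 0.631 s⁻¹. In steady state, catalyst intermediate B stands to catalyst intermediate A as onward rate over breakup rate, 2.87. Free catalyst stands to catalyst intermediate A as the sum of both exits over the binding rate constant 5.0 M⁻¹ s⁻¹ times c(reagent). Dividing that sum by the binding rate constant and by 3.87 gives the crossover reagent, 0.0366 M, the c(reagent) at which free catalyst holds half of the catalyst. Its share is then crossover over crossover plus c(reagent).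

At the turnover reckoned for the charge, this conversion takes about 105 s. By then dimer formation by itself leaves 0.0456 M, and the product takes 0.0510 M of reagent besides. These losses overlap, but I expect c(reagent) below crossover, with free catalyst ahead; I carry the share no further by hand.

The forecast sides with the second chemist, “so the reagent collapses”: free catalyst, 74%, order 1.25.

The flask reaches that conversion at 169 s with free catalyst at 73.1%, catalyst intermediate B at 20.2%, catalyst intermediate A at 6.73%, and an apparent order of 1.2. The first chemist's region is the early flask: catalyst intermediate B holds 62.5% at 8.00 s and 52.1% at 40.0 s. Through the crossover, the share read here corresponds to c(reagent) near 0.0135 M.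

The loss of reagent to homo dimer is the largest single effect on this rate. In the flask without that step, c(reagent) at this conversion is about the charge less what the substrate used, 0.111 M, which is above crossover, so the crossover gives catalyst intermediate B 55.8% of the catalyst and a rate 2.77 times the actual one. The run without that step gives 2.77 times the actual rate.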